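**Plan**

Locants used throughout: the seven-membered ring is C1(O-tigloyl)–C2–C3(O-senecioyl)–C4(Me)–C5–C10–C11(Me2); the cyclohexenone is C5–C6(=O)–C7=C8(Me)–C9–C10; the cyclobutane is C4–C5–C10–C9.
Retrosynthesis: the two esters and the enone (a 1,3-transposed C8 ketone) go first; the cyclobutane is opened at C4–C9 (C4 enolate plus C8,C9-epoxide); C10–C11 is then cut by a retro-Cope that ties C2, C3 and C4 into a temporary cyclopropane; the cyclopropane falls into a vinylcarbenoid and a triene.
Enabling feature: in the seven-membered ring the oxygenated C1 (as enol ether C1=C2) and the C4–C5 bond (as an alkene) flank C3 in a 1,4-diene relationship with C10–C11 opposite C3, which is the retron of a cis-divinylcyclopropane rearrangement.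
Forward order: cyclohexadiene ring (from cyclohexenone) → cyclopropane → seven-membered ring by strain-releasing Cope closure of C10–C11 → cyclobutane by reductive epoxide alkylation (C4–C9) → esters → transposed enone.
Stereochemistry: the chiral dirhodium catalyst sets the cyclopropane, whose chirality passes to C10 in the Cope step; a temporary C3 carbinol (ligand-controlled borylation) directs C1 (1,3-anti reduction); C5, C8/C9 and C4 follow from attack anti to C11 and from ring constraint; C3 is finally set anti to C1 by Evans–Tishchenko hydride delivery.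

Key step: step 6

Remark: the facial sense of Rh2(S-PTAD)4 in step 5 and of the SEGPHOS ligand in step 9 is assigned by analogy with related reactions; if either proves opposite, the enantiomeric catalyst or ligand is used.

**Route**

Step 1
Reactants: 1 cyclohex-2-en-1-one
Product: 2 cyclohexa-1,3-dien-1-yl trifluoromethanesulfonate
Conditions: Tf2O, 2,6-di-tert-butyl-4-methylpyridine, CH2Cl2, 0 to 25 °C
Reagents that add atoms: trifluoromethanesulfonic anhydride, O=S(=O)(OS(=O)(=O)C(F)(F)F)C(F)(F)F
Why: O-sulfonylation of the enone and loss of the γ-proton under thermodynamic control should give the linear conjugated dienyl triflate (dienol triflate formation); no stereocentre is formed.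

Step 2
Reactants: 2 cyclohexa-1,3-dien-1-yl trifluoromethanesulfonate; 3 4,4,5,5-tetramethyl-2-(prop-1-en-2-yl)-1,3,2-dioxaborolane
Product: 4 1-(prop-1-en-2-yl)cyclohexa-1,3-diene
Conditions: Pd(PPh3)4 (3 mol %), K3PO4, 1,4-dioxane/H2O, 50 °C
Reagents that add atoms: none
Why: Suzuki–Miyaura coupling of an alkenyl triflate with an alkenylboronate keeps both double-bond positions and should give the triene, which is used at once because it can aromatise.

Step 3
Reactants: 5 methyl 4-methyl-3-oxopentanoate
Product: 6 methyl 2-diazo-4-methyl-3-oxopentanoate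
Conditions: 4-acetamidobenzenesulfonyl azide, Et3N, MeCN, 0 to 25 °C
Reagents that add atoms: 4-acetamidobenzenesulfonyl azide, CC(=O)Nc1ccc(cc1)S(=O)(=O)N=[N+]=[N-]
Why: Regitz diazo transfer to the active methylene of a β-keto ester.

Step 4
Reactants: 6 methyl 2-diazo-4-methyl-3-oxopentanoate
Product: 7 methyl 3-(tert-butyldimethylsilyloxy)-2-diazo-4-methylpent-3-enoate
Conditions: TBSOTf, Et3N, CH2Cl2, 0 °C
Reagents that add atoms: tert-butyldimethylsilyl trifluoromethanesulfonate, CC(C)(C)[Si](C)(C)OS(=O)(=O)C(F)(F)F
Why: Soft enolisation and O-silylation at the only enolisable position (the isopropyl CH) should give the 2-siloxyvinyl diazoacetate, whose fully substituted vinyl terminus is the future C11.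

Step 5
Reactants: 7 methyl 3-(tert-butyldimethylsilyloxy)-2-diazo-4-methylpent-3-enoate; 4 1-(prop-1-en-2-yl)cyclohexa-1,3-diene
Product: 8 methyl 1-[1-(tert-butyldimethylsilyloxy)-2-methylprop-1-en-1-yl]-2-(cyclohexa-1,3-dien-1-yl)-2-methylcyclopropane-1-carboxylate (siloxyvinyl on C2 and dienyl on C4 cis)
Conditions: Rh2(S-PTAD)4 (1 mol %), 4 (2 equiv), 2,2-dimethylbutane, −26 to 0 °C
Reagents that add atoms: none
Why: Rhodium-carbenoid cyclopropanation by a donor/acceptor vinylcarbenoid at the least hindered, terminal 1,1-disubstituted alkene of 4; the chiral dirhodium tetracarboxylate should set C2 and C4, the addition is stereospecific and places the siloxyvinyl donor cis to the dienyl group as in vinylcarbenoid/diene formal (4+3) cycloadditions, and the fully substituted vinyl terminus suppresses vinylogous attack.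

Step 6
Reactants: 8 cis-divinylcyclopropane ester
Product: 9 bicyclic siloxy triene ester (seven-membered ring C1(OTBS)=C2(CO2Me)–C3H2–C4(Me)=C5–C10H–C11Me2 fused to the cyclohexene C5–C6–C7–C8=C9–C10)
Conditions: toluene, 2,6-di-tert-butyl-4-methylphenol (trace), 110 °C
Reagents that add atoms: none
Why: Concerted [3,3]-sigmatropic shift (cis-divinylcyclopropane to cycloheptadiene Cope rearrangement) through the endo boat transition state, in which the C2–C4 bond of the three-membered ring breaks as C11 of the siloxyvinyl group bonds to C10 of the cyclohexadienyl group, driven by release of cyclopropane strain and helped by the push–pull substitution at C2. The closest known reaction type is the Cope step of vinylcarbenoid/diene formal (4+3) cycloadditions and of 2-siloxyvinyl vinylcyclopropanes. It closes the seven-membered ring C1–C2–C3–C4–C5–C10–C11 in a pericyclic 3,3 mode, enlarging the three-membered ring by four atoms. The new stereocentre C10 is controlled by the cyclopropane configuration at C4, because the boat geometry lets C11 reach only the face of C10 held over the small ring, so the chirality set in step 5 is transferred. The step needs the two alkenyl groups cis, which step 5 secures, and must tolerate one inward methyl on C11, which raises the barrier and is the reason for heating, while the ring carbon C9 on C10 points outward. A competing homodienyl 1,5-hydrogen shift should not occur because no hydrogen-bearing alkyl group stands cis to an alkenyl group.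

Step 7
Reactants: 9 bicyclic siloxy triene ester
Product: 11 bicyclic C1 ketone (C4=C5 and C8=C9 alkenes), via β-keto ester 10 (not isolated)
Conditions: 1 M HCl, THF, 0 °C; then LiCl, H2O, DMSO, 140 °C
Reagents that add atoms: none
Why: Acid hydrolysis of the silyl enol ether followed by Krapcho dealkoxycarbonylation removes the activating ester; C10 is not α to the carbonyl and keeps its configuration.

Step 8
Reactants: 11 bicyclic C1 ketone
Product: 13 bicyclic 2,4-dienone, via trimethylsilyl enol ether 12 (not isolated)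
Conditions: LiN(SiMe3)2, Me3SiCl, THF, −78 °C; then Pd(OAc)2, MeCN, 25 °C
Reagents that add atoms: chlorotrimethylsilane, C[Si](C)(C)Cl (silyl group of intermediate 12 only)
Why: Saegusa–Ito oxidation; C2 is the only enolisable α-carbon because C11 is quaternary, so the C2=C3 alkene should form.

Step 9
Reactants: 13 bicyclic 2,4-dienone
Product: 15 3-hydroxy ketone (3-OH cis to H-10), via β-boryl ketone 14 (not isolated)
Conditions: CuCl (5 mol %), NaOtBu (10 mol %), (R)-DTBM-SEGPHOS (6 mol %), B2pin2, MeOH, THF, 25 °C; then H2O2, pH 7 phosphate buffer, 0 °C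
Reagents that add atoms: hydrogen peroxide, OO (hydroxyl oxygen of 15); bis(pinacolato)diboron, CC1(C)OB(OC1(C)C)B1OC(C)(C)C(C)(C)O1 (boryl group of intermediate 14 only)
Why: Copper-catalysed asymmetric conjugate borylation should go 1,4 and not 1,6 because the δ-carbon C5 is fully substituted; the ligand sets C3 with boron syn to H-10, and the C–B bond is oxidised with retention.

Step 10
Reactants: 15 3-hydroxy ketone
Product: 16 1,3-anti diol (1-OH trans and 3-OH cis to H-10)
Conditions: Me4NBH(OAc)3, MeCN/AcOH, −30 °C
Reagents that add atoms: none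
Why: Evans–Saksena hydroxyl-directed reduction, in which the alkoxy(diacetoxy)borohydride formed at O3 delivers hydride intramolecularly to C1 and should give the 1,3-anti diol, setting C1.

Step 11
Reactants: 16 1,3-anti diol
Product: 17 1-hydroxy enone (C3 ketone conjugated to C4=C5)
Conditions: MnO2 (activated, 20 equiv), CH2Cl2, 25 °C
Reagents that add atoms: none
Why: Allylic oxidation by MnO2 should touch only the C3 carbinol and spare the saturated C1 carbinol, which puts the carbonyl at C3 where the cyclobutane closure needs it.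

Step 12
Reactants: 17 1-hydroxy enone
Product: 18 1-(tert-butyldimethylsilyloxy) enone
Conditions: TBSOTf, 2,6-lutidine, CH2Cl2, −78 to 0 °C
Reagents that add atoms: tert-butyldimethylsilyl trifluoromethanesulfonate, CC(C)(C)[Si](C)(C)OS(=O)(=O)C(F)(F)F
Why: Silylation of the hindered secondary alcohol with the silyl triflate; the ether prevents alkoxide formation and retro-aldol cleavage in step 14.

Step 13
Reactants: 18 1-silyloxy enone
Product: 19 8,9-epoxy enone (epoxide oxygen on the face of H-10)
Conditions: 3-chloroperoxybenzoic acid, NaHCO3, CH2Cl2, 0 °C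
Reagents that add atoms: 3-chloroperoxybenzoic acid, OOC(=O)c1cccc(Cl)c1
Why: Prilezhaev epoxidation of the only electron-rich alkene (the tetrasubstituted enone alkene is deactivated); the peracid should approach anti to the C10–C11 bond, on the face of H-10.

Step 14
Reactants: 19 8,9-epoxy enone
Product: 22 tricyclic 8-hydroxy 3-ketone (longipinane skeleton), via silyl enol ether 20 (not isolated), via lithium enolate 21 (not isolated)
Conditions: [(Ph3P)CuH]6 (5 mol %), PhMe2SiH, toluene, 25 °C; then MeLi, THF, −78 to 0 °C; HMPA, 25 to 40 °C; H2O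
Reagents that add atoms: dimethylphenylsilane, C[SiH](C)c1ccccc1 (silyl group of intermediate 20 only); methyllithium, [Li]C (lithium of intermediate 21 only)
Why: Copper hydride 1,4-hydrosilylation gives the C3–C4 enol silane regiospecifically, with hydride adding to C5 on the H-10 face (anti to both allylic C–C bonds at C10) to make the cis ring fusion; the lithium enolate released by MeLi then opens the epoxide at C9 with inversion in a 4-exo-tet intramolecular alkylation (reductive enolate alkylation), and the configuration of the new quaternary C4 is fixed by the two rings it joins.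

Step 15
Reactants: 22 tricyclic 8-hydroxy 3-ketone
Product: 23 tricyclic 3,8-diketone (1-OTBS)
Conditions: Dess–Martin periodinane, NaHCO3, CH2Cl2, 25 °C
Reagents that add atoms: none
Why: Dess–Martin oxidation of the secondary alcohol; the ketone keeps C8 from being acylated later and is the handle for the enone.

Step 16
Reactants: 23 tricyclic 3,8-diketone
Product: 24 tricyclic 1-hydroxy 3,8-diketone
Conditions: HF·pyridine, THF, 0 to 25 °C
Reagents that add atoms: none
Why: Acidic fluoride cleaves the silyl ether without base, which should avoid retro-aldol cleavage of the β-hydroxy ketone.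

Step 17
Reactants: 24 tricyclic 1-hydroxy 3,8-diketone; 25 (E)-2-methylbut-2-enal
Product: 26 1-O-tigloyl 3-hydroxy 8-ketone (3-OH anti to O1)
Conditions: SmI2 (30 mol %), 25 (5 equiv), THF, −10 °C
Reagents that add atoms: none
Why: Evans–Tishchenko reaction, in which the samarium-bound hemiacetal formed from the C1 hydroxyl and 25 transfers hydride intramolecularly to the C3 carbonyl; this should give the 1,3-anti carbinol, leave the tigloyl group on O1 and spare the C8 ketone, which has no β-hydroxyl.

Step 18
Reactants: 26 1-O-tigloyl 3-hydroxy 8-ketone; 27 3-methylbut-2-enoyl chloride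
Product: 28 1-O-tigloyl 3-O-senecioyl 8-ketone
Conditions: pyridine, 4-(dimethylamino)pyridine (cat.), CH2Cl2, 0 to 25 °C
Reagents that add atoms: none
Why: Acylation of the hindered C3 alcohol through the acylpyridinium ion; pyridine in place of a trialkylamine should avoid ketene formation and loss of conjugation in the senecioyl group.

Step 19
Reactants: 28 1-O-tigloyl 3-O-senecioyl 8-ketone
Product: 29 diester 6-en-8-one
Conditions: 2-iodoxybenzoic acid, DMSO, 75 °C
Reagents that add atoms: none
Why: IBX α,β-dehydrogenation of the ketone; only C7 can be enolised because C9 is a bridgehead, so the C6=C7 alkene should result.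

Step 20
Reactants: 29 diester 6-en-8-one
Product: 30 diester tertiary allylic alcohol (8-methyl-6-en-8-ol)
Conditions: MeMgBr, CeCl3, THF, −78 °C
Reagents that add atoms: methylmagnesium bromide, C[Mg]Br
Why: Organocerium 1,2-addition to the enone carbonyl, which should be faster than attack on the two hindered unsaturated esters and come from the face away from the C4 methyl; the C8 configuration is lost again in step 21.

Step 21
Reactants: 30 diester tertiary allylic alcohol
Product: 31 target diester enone
Conditions: pyridinium chlorochromate [C5H5NH][CrO3Cl], NaOAc, CH2Cl2, 25 °C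
Reagents that add atoms: none
Why: Babler–Dauben oxidative transposition, a [3,3] shift of the tertiary allylic chromate ester to C6 followed by oxidation, should give the enone C6(=O)–C7=C8(Me).

**Compound list**

1 | cyclohex-2-en-1-one | O=C1C=CCCC1 | starting material
2 | cyclohexa-1,3-dien-1-yl trifluoromethanesulfonate | O=S(=O)(OC1=CC=CCC1)C(F)(F)F | intermediate
3 | 4,4,5,5-tetramethyl-2-(prop-1-en-2-yl)-1,3,2-dioxaborolane | C=C(C)B1OC(C)(C)C(C)(C)O1 | starting material
4 | 1-(prop-1-en-2-yl)cyclohexa-1,3-diene | C=C(C)C1=CC=CCC1 | intermediate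
5 | methyl 4-methyl-3-oxopentanoate | COC(=O)CC(=O)C(C)C | starting material
6 | methyl 2-diazo-4-methyl-3-oxopentanoate | COC(=O)C(=[N+]=[N-])C(=O)C(C)C | intermediate
7 | methyl 3-(tert-butyldimethylsilyloxy)-2-diazo-4-methylpent-3-enoate | COC(=O)C(=[N+]=[N-])C(O[Si](C)(C)C(C)(C)C)=C(C)C | intermediate
8 | methyl 1-[1-(tert-butyldimethylsilyloxy)-2-methylprop-1-en-1-yl]-2-(cyclohexa-1,3-dien-1-yl)-2-methylcyclopropane-1-carboxylate; ring carbons C2 (ester, siloxyvinyl), C3 (CH2), C4 (methyl, dienyl); siloxyvinyl and dienyl cis | COC(=O)[C@]1(C(O[Si](C)(C)C(C)(C)C)=C(C)C)C[C@@]1(C)C2=CC=CCC2 | intermediate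
9 | bicyclo[5.4.0]undecatriene: C1(OTBS)=C2(CO2Me), C3H2, C4(Me)=C5, C8=C9, C11Me2; H-10 as in the target | CC(C)(C)[Si](C)(C)OC1=C(C(=O)OC)CC(C)=C2CCC=C[C@@H]2C1(C)C | intermediate
10 | β-keto ester from 9 (C1 ketone, C2 methyl ester; not isolated) | O=C1C(C(=O)OC)CC(C)=C2CCC=C[C@@H]2C1(C)C | intermediate
11 | bicyclic C1 ketone with C4=C5 and C8=C9 alkenes | O=C1CCC(C)=C2CCC=C[C@@H]2C1(C)C | intermediate
12 | C1 trimethylsilyl enol ether of 11 (C1=C2; not isolated) | C[Si](C)(C)OC1=CCC(C)=C2CCC=C[C@@H]2C1(C)C | intermediate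
13 | bicyclic 2,4-dienone (C1 ketone, C2=C3, C4=C5, C8=C9) | O=C1C=CC(C)=C2CCC=C[C@@H]2C1(C)C | intermediate
14 | 3-(pinacolboryl) ketone, boron cis to H-10 (not isolated) | O=C1C[C@@H](B3OC(C)(C)C(C)(C)O3)C(C)=C2CCC=C[C@@H]2C1(C)C | intermediate
15 | 3-hydroxy ketone, 3-OH cis to H-10 | O=C1C[C@@H](O)C(C)=C2CCC=C[C@@H]2C1(C)C | intermediate
16 | 1,3-anti diol, 1-OH trans and 3-OH cis to H-10 | O[C@@H]1C[C@@H](O)C(C)=C2CCC=C[C@@H]2C1(C)C | intermediate
17 | 1-hydroxy enone (C3 ketone, C4=C5, C8=C9) | O[C@@H]1CC(=O)C(C)=C2CCC=C[C@@H]2C1(C)C | intermediate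
18 | 1-(tert-butyldimethylsilyloxy) enone | CC(C)(C)[Si](C)(C)O[C@@H]1CC(=O)C(C)=C2CCC=C[C@@H]2C1(C)C | intermediate
19 | 8,9-epoxy enone, epoxide oxygen cis to H-10 | CC(C)(C)[Si](C)(C)O[C@@H]1CC(=O)C(C)=C2CC[C@H]3O[C@H]3[C@@H]2C1(C)C | intermediate
20 | C3 dimethylphenylsilyl enol ether (C3=C4), H-5 cis to H-10 (not isolated) | CC(C)(C)[Si](C)(C)O[C@@H]1CC(O[Si](C)(C)c4ccccc4)=C(C)[C@@H]2CC[C@H]3O[C@H]3[C@@H]2C1(C)C | intermediate
21 | C3 lithium enolate (not isolated) | CC(C)(C)[Si](C)(C)O[C@@H]1CC(O[Li])=C(C)[C@@H]2CC[C@H]3O[C@H]3[C@@H]2C1(C)C | intermediate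
22 | tricyclo[5.4.0.0(2,8)]undecane (longipinane) skeleton: 1-OTBS, C3 ketone, 8-OH cis to H-9 and H-10 | CC(C)(C)[Si](C)(C)O[C@@H]1CC(=O)[C@@]2(C)[C@@H]3CC[C@@H](O)[C@H]2[C@@H]3C1(C)C | intermediate
23 | tricyclic 3,8-diketone, 1-OTBS | CC(C)(C)[Si](C)(C)O[C@@H]1CC(=O)[C@@]2(C)[C@@H]3CCC(=O)[C@H]2[C@@H]3C1(C)C | intermediate
24 | tricyclic 1-hydroxy 3,8-diketone | O[C@@H]1CC(=O)[C@@]2(C)[C@@H]3CCC(=O)[C@H]2[C@@H]3C1(C)C | intermediate
25 | (E)-2-methylbut-2-enal | C/C=C(\C)C=O | starting material
26 | 1-O-tigloyl 3-hydroxy 8-ketone, 3-OH anti to O1 | C/C=C(\C)C(=O)O[C@@H]1C[C@@H](O)[C@@]2(C)[C@@H]3CCC(=O)[C@H]2[C@@H]3C1(C)C | intermediate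
27 | 3-methylbut-2-enoyl chloride | CC(C)=CC(=O)Cl | starting material
28 | 1-O-tigloyl 3-O-senecioyl 8-ketone | C/C=C(\C)C(=O)O[C@@H]1C[C@@H](OC(=O)C=C(C)C)[C@@]2(C)[C@@H]3CCC(=O)[C@H]2[C@@H]3C1(C)C | intermediate
29 | diester 6-en-8-one | C/C=C(\C)C(=O)O[C@@H]1C[C@@H](OC(=O)C=C(C)C)[C@@]2(C)[C@@H]3C=CC(=O)[C@H]2[C@@H]3C1(C)C | intermediate
30 | diester 8-methyl-6-en-8-ol, methyl anti to the C4 bridge | C/C=C(\C)C(=O)O[C@@H]1C[C@@H](OC(=O)C=C(C)C)[C@@]2(C)[C@@H]3C=C[C@](C)(O)[C@H]2[C@@H]3C1(C)C | intermediate
31 | target: 1-O-tigloyl 3-O-senecioyl diester of the tricyclic enone C6(=O)–C7=C8(Me) | C/C=C(\C)C(=O)O[C@@H]1C[C@@H](OC(=O)C=C(C)C)[C@@]2(C)[C@@H]3C(=O)C=C(C)[C@H]2[C@@H]3C1(C)C | target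

**Count and risks**

Total step count: 21. Longest linear sequence: 19 steps (steps 1, 2 and 5 to 21); steps 3 and 4 form the second branch.

Step 14 is the most likely to fail. The lithium enolate may be too unreactive toward the epoxide, may alkylate on oxygen, or the hydride may add to the wrong face of C5 so that the enolate cannot reach C9. The fallback sets out from 18 and replaces the epoxide by a harder leaving group. Dihydroxylation of the C8=C9 alkene (OsO4 cat., N-methylmorpholine N-oxide) on the H-10 face should give the cis-8,9-diol F1. SOCl2/Et3N and then RuCl3 (cat.)/NaIO4 convert it into the 8,9-cyclic sulfate F2. The same copper hydride hydrosilylation gives the C3 silyl enol ether F3, and MeLi releases the lithium enolate F4, which should displace the sulfate at C9 far more readily and give the lithium 8-O-sulfate F5. Mild acid hydrolysis (H2SO4 cat., THF/H2O) of F5 returns to the route at 22.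

Step 17 is the second risk. Hydride transfer from a hemiacetal of an α,β-unsaturated aldehyde may be slow, and the enal may be consumed by reduction or conjugate side reactions at samarium. The fallback sets out from 24 and runs the Evans–Tishchenko reaction with acetaldehyde (SmI2 cat.) to give the 1-acetate 3-alcohol F6. Acylation with 27 gives the 1-acetate 3-senecioate F7. Selective methanolysis of the acetate (Mg(OMe)2, MeOH, 0 °C; the trans disposition of O1 and O3 disfavours acyl migration) gives the 1-alcohol 3-senecioate F8. Yamaguchi esterification with (E)-2-methylbut-2-enoic acid (2,4,6-trichlorobenzoyl chloride, Et3N, 4-(dimethylamino)pyridine) returns to the route at 28.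

Step 9 is the third risk. Competing 1,6-addition, weak facial control by the ligand on a chiral dienone, or β-elimination of the aldol product during oxidation may lower the outcome. The fallback sets out from 13. Nucleophilic epoxidation of the C2=C3 alkene (t-BuOOH, 1,8-diazabicyclo[5.4.0]undec-7-ene), expected on the face away from C9, gives the 2,3-epoxy ketone F9. Reductive opening of the α-C–O bond (SmI2, THF/MeOH, −90 °C) returns to the route at 15.

**Further compounds**

F1 | step 14 | 8,9-cis-diol of enone 18, both hydroxyls cis to H-10 | CC(C)(C)[Si](C)(C)O[C@@H]1CC(=O)C(C)=C2CC[C@@H](O)[C@@H](O)[C@@H]2C1(C)C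
F2 | step 14 | 8,9-cyclic sulfate of F1 | CC(C)(C)[Si](C)(C)O[C@@H]1CC(=O)C(C)=C2CC[C@H]3OS(=O)(=O)O[C@H]3[C@@H]2C1(C)C
F3 | step 14 | C3 dimethylphenylsilyl enol ether of F2, H-5 cis to H-10 | CC(C)(C)[Si](C)(C)O[C@@H]1CC(O[Si](C)(C)c4ccccc4)=C(C)[C@@H]2CC[C@H]3OS(=O)(=O)O[C@H]3[C@@H]2C1(C)C
F4 | step 14 | C3 lithium enolate of F2 | CC(C)(C)[Si](C)(C)O[C@@H]1CC(O[Li])=C(C)[C@@H]2CC[C@H]3OS(=O)(=O)O[C@H]3[C@@H]2C1(C)C
F5 | step 14 | lithium 8-O-sulfate of tricycle 22 | CC(C)(C)[Si](C)(C)O[C@@H]1CC(=O)[C@@]2(C)[C@@H]3CC[C@@H](OS(=O)(=O)O[Li])[C@H]2[C@@H]3C1(C)C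
F6 | step 17 | 1-O-acetyl 3-hydroxy 8-ketone, 3-OH anti to O1 | CC(=O)O[C@@H]1C[C@@H](O)[C@@]2(C)[C@@H]3CCC(=O)[C@H]2[C@@H]3C1(C)C
F7 | step 17 | 1-O-acetyl 3-O-senecioyl 8-ketone | CC(=O)O[C@@H]1C[C@@H](OC(=O)C=C(C)C)[C@@]2(C)[C@@H]3CCC(=O)[C@H]2[C@@H]3C1(C)C
F8 | step 17 | 1-hydroxy 3-O-senecioyl 8-ketone | O[C@@H]1C[C@@H](OC(=O)C=C(C)C)[C@@]2(C)[C@@H]3CCC(=O)[C@H]2[C@@H]3C1(C)C
F9 | step 9 | 2,3-epoxy ketone from 13, epoxide oxygen cis to H-10 | O=C1[C@H]3O[C@H]3C(C)=C2CCC=C[C@@H]2C1(C)C
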